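**Retrosynthetic overview**
1. The target is the anti-(2S,3S)-2-aryl-3-benzylsuccinic acid 4-methyl ester. The last two operations only unmask it: auxiliary hydrolysis, then fluoride desilylation.
2. Key disconnection: the central C2–C3 bond. It is closed late by SN2 displacement (inversion) of an (S)-α-triflyloxy ester (fragment B) with the Evans sodium enolate of an arylacetyl imide (fragment A).
3. Fragment A: the aryl–CH2 bond comes from Pd-catalysed α-arylation of tert-butyl acetate with O-silylated 4-bromophenol, followed by ester cleavage and N-acylation of the auxiliary.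
4. Fragment B: the aryl–CH2 bond comes from Cu-catalysed opening of methyl (S)-glycidate with an aryl Grignard reagent. The aryl–prenyl bond comes from ortho-C-prenylation of 3-bromophenol.
5. No ring is formed at any stage. Both benzene rings are bought intact, and the oxazolidinone ring is only a borrowed auxiliary.

Assumption: the recoverable auxiliary (S)-4-benzyl-1,3-oxazolidin-2-one is handled as a reagent without a compound number, since none of its atoms remain in the target. The target SMILES is read as the (2S,3S) anti isomer.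

**Fragment A**

Step 1
Reactants: 1 4-bromophenol
Product: 2 (4-bromophenoxy)triisopropylsilane
Conditions: iPr3SiCl (1.1 equiv), imidazole (2 equiv), DMF, rt
Reagents that add atoms: triisopropylsilyl chloride, CC(C)[Si](Cl)(C(C)C)C(C)C
Why: Imidazole-promoted O-silylation (silyl ether protection) masks the acidic phenol with a group that tolerates strong bases, TFA and LiOOH yet falls to fluoride at the end.

Step 2
Reactants: 2 (4-bromophenoxy)triisopropylsilane; 3 tert-butyl acetate
Product: 5 tert-butyl 2-[4-(triisopropylsilyloxy)phenyl]acetate, via lithium ester enolate 4 (not isolated)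
Conditions: LiN(SiMe3)2 (2.3 equiv), Pd(dba)2 (2 mol %), P(tBu)3 (4 mol %), toluene, rt
Reagents that add atoms: none
Why: Palladium-catalysed α-arylation of an ester enolate (oxidative addition of the aryl bromide to zerovalent palladium, transmetalation with the lithium enolate, reductive elimination) forges the aryl–CH2 bond, and the bulky tert-butyl ester suppresses Claisen self-condensation.

Step 3
Reactants: 5 tert-butyl 2-[4-(triisopropylsilyloxy)phenyl]acetate
Product: 6 2-[4-(triisopropylsilyloxy)phenyl]acetic acid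
Conditions: TFA/CH2Cl2 1:4, 0 °C → rt
Reagents that add atoms: none
Why: Acidolysis of the tert-butyl ester (E1 loss of isobutene) frees the acid, while the hindered aryl triisopropylsilyl ether is stable to anhydrous TFA.

Step 4
Reactants: 6 2-[4-(triisopropylsilyloxy)phenyl]acetic acid
Product: 8 (4S)-4-benzyl-3-{2-[4-(triisopropylsilyloxy)phenyl]acetyl}-1,3-oxazolidin-2-one, via mixed pivalic anhydride 7 (not isolated)
Conditions: tBuCOCl (1.05 equiv), Et3N (2.5 equiv), THF, −20 °C; then LiCl (1.1 equiv), (S)-4-benzyl-1,3-oxazolidin-2-one (1.0 equiv), −20 °C → rt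
Reagents that add atoms: (S)-4-benzyl-1,3-oxazolidin-2-one, O=C1N[C@@H](Cc2ccccc2)CO1
Why: Mixed-anhydride N-acylation of the Evans auxiliary works because the LiCl-activated oxazolidinone attacks the less hindered arylacetyl carbonyl of 7, and the stereocentre of the auxiliary is brought in unchanged.

**Fragment B**

Step 5
Reactants: 9 3-bromophenol; 10 prenyl bromide (1-bromo-3-methylbut-2-ene)
Product: 12 5-bromo-2-(3-methylbut-2-en-1-yl)phenol, via sodium 3-bromophenoxide 11 (not isolated)
Conditions: NaH (1.0 equiv), toluene, 0 °C → rt; then 10 (1.05 equiv), rt, 16 h; chromatography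
Reagents that add atoms: none
Why: Ortho-selective C-alkylation of a phenoxide (SN2 on prenyl bromide) is favoured over O-alkylation by the tight sodium ion pair in non-polar toluene, and C6 (para to Br) reacts rather than C2, which is squeezed between O and Br.

Step 6
Reactants: 12 5-bromo-2-(3-methylbut-2-en-1-yl)phenol
Product: 13 [5-bromo-2-(3-methylbut-2-en-1-yl)phenoxy]triisopropylsilane
Conditions: iPr3SiCl (1.2 equiv), imidazole (2.5 equiv), DMF, rt → 40 °C
Reagents that add atoms: triisopropylsilyl chloride, CC(C)[Si](Cl)(C(C)C)C(C)C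
Why: O-Silylation removes the acidic proton before Grignard formation and blocks acid-induced chroman formation between the phenol and the neighbouring prenyl group.

Step 7
Reactants: 13 [5-bromo-2-(3-methylbut-2-en-1-yl)phenoxy]triisopropylsilane; 14 methyl (2S)-oxirane-2-carboxylate (methyl (S)-glycidate)
Product: 17 methyl (2S)-2-hydroxy-3-[4-(3-methylbut-2-en-1-yl)-3-(triisopropylsilyloxy)phenyl]propanoate, via aryl Grignard reagent 15 (not isolated), via bromomagnesium alkoxide 16 (not isolated)
Conditions: Mg turnings, THF, 40 °C; then CuBr·SMe2 (10 mol %), 14 (1.2 equiv), THF, −30 °C; sat. aq NH4Cl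
Reagents that add atoms: none
Why: In this copper-catalysed Grignard opening of a terminal epoxide the arylcopper species attacks the unsubstituted CH2 of the glycidate faster than the ester, so the C2–O bond is untouched and the S configuration of 14 is carried into 17.

Step 8
Reactants: 17 methyl (2S)-2-hydroxy-3-[4-(3-methylbut-2-en-1-yl)-3-(triisopropylsilyloxy)phenyl]propanoate
Product: 18 methyl (2S)-3-[4-(3-methylbut-2-en-1-yl)-3-(triisopropylsilyloxy)phenyl]-2-(trifluoromethylsulfonyloxy)propanoate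
Conditions: Tf2O (1.15 equiv), 2,6-lutidine (1.4 equiv), CH2Cl2, −78 → −30 °C; cold wash, short silica plug, used at once
Reagents that add atoms: triflic anhydride, O=S(=O)(C(F)(F)F)OS(=O)(=O)C(F)(F)F
Why: O-Triflation of the secondary alcohol with a hindered non-nucleophilic base does not break the C–O bond, so the S configuration is retained in the activated ester.

**Coupling and end game**

Step 9
Reactants: 8 (4S)-4-benzyl-3-{2-[4-(triisopropylsilyloxy)phenyl]acetyl}-1,3-oxazolidin-2-one; 18 methyl (2S)-3-[4-(3-methylbut-2-en-1-yl)-3-(triisopropylsilyloxy)phenyl]-2-(trifluoromethylsulfonyloxy)propanoate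
Product: 20 methyl (2S,3S)-4-[(4S)-4-benzyl-2-oxo-1,3-oxazolidin-3-yl]-2-[4-(3-methylbut-2-en-1-yl)-3-(triisopropylsilyloxy)benzyl]-4-oxo-3-[4-(triisopropylsilyloxy)phenyl]butanoate, via sodium Z-enolate 19 (not isolated)
Conditions: NaN(SiMe3)2 (1.0 equiv), THF, −78 °C, 45 min; then 18 (1.1 equiv), −78 → −30 °C
Reagents that add atoms: none
Why: This is an Evans asymmetric alkylation merged with a stereospecific SN2 displacement, in which the chelated Z-enolate reacts on the face opposite the benzyl group of the (S)-auxiliary (aryl-bearing centre S) and backside attack inverts the (S)-triflate carbon, which is again named S only because the CIP priorities change, giving the anti-succinate.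

Step 10
Reactants: 20 methyl (2S,3S)-4-[(4S)-4-benzyl-2-oxo-1,3-oxazolidin-3-yl]-2-[4-(3-methylbut-2-en-1-yl)-3-(triisopropylsilyloxy)benzyl]-4-oxo-3-[4-(triisopropylsilyloxy)phenyl]butanoate
Product: 23 (2S,3S)-4-methoxy-3-[4-(3-methylbut-2-en-1-yl)-3-(triisopropylsilyloxy)benzyl]-4-oxo-2-[4-(triisopropylsilyloxy)phenyl]butanoic acid, via lithium peroxycarboxylate 21 (not isolated), via lithium carboxylate 22 (not isolated)
Conditions: LiOH (2 equiv), 30% H2O2 (5 equiv), THF/H2O 3:1, 0 °C; aq Na2SO3, 0 °C; 1 M HCl to pH 3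
Reagents that add atoms: hydrogen peroxide, OO
Why: In the Evans LiOOH hydrolysis the small, highly nucleophilic hydroperoxide anion attacks the exocyclic imide carbonyl in preference to the carbamate and the hindered methyl ester, sulfite reduces the peracid salt before acidification so the prenyl alkene is not epoxidised, and neither stereocentre is touched.

Step 11
Reactants: 23 (2S,3S)-4-methoxy-3-[4-(3-methylbut-2-en-1-yl)-3-(triisopropylsilyloxy)benzyl]-4-oxo-2-[4-(triisopropylsilyloxy)phenyl]butanoic acid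
Product: 24 (2S,3S)-3-[3-hydroxy-4-(3-methylbut-2-en-1-yl)benzyl]-2-(4-hydroxyphenyl)-4-methoxy-4-oxobutanoic acid (CNP0437978.1)
Conditions: Bu4NF (3 equiv), AcOH (3 equiv), THF, 0 °C → rt; pH 3 buffer work-up
Reagents that add atoms: none
Why: Fluoride-induced desilylation is driven by the strong Si–F bond and is buffered with AcOH, so the phenoxides are protonated at once and the methyl ester, the prenyl group and both stereocentres stay intact.

**Compound list**
1 | 4-bromophenol | Oc1ccc(Br)cc1 | starting material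
2 | (4-bromophenoxy)triisopropylsilane | CC(C)[Si](Oc1ccc(Br)cc1)(C(C)C)C(C)C | intermediate
3 | tert-butyl acetate | CC(=O)OC(C)(C)C | starting material
4 | lithium enolate of tert-butyl acetate | [Li+].[O-]C(=C)OC(C)(C)C | intermediate
5 | tert-butyl 2-[4-(triisopropylsilyloxy)phenyl]acetate | CC(C)(C)OC(=O)Cc1ccc(O[Si](C(C)C)(C(C)C)C(C)C)cc1 | intermediate
6 | 2-[4-(triisopropylsilyloxy)phenyl]acetic acid | OC(=O)Cc1ccc(O[Si](C(C)C)(C(C)C)C(C)C)cc1 | intermediate
7 | 2-[4-(triisopropylsilyloxy)phenyl]acetic pivalic anhydride | CC(C)(C)C(=O)OC(=O)Cc1ccc(O[Si](C(C)C)(C(C)C)C(C)C)cc1 | intermediate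
8 | (4S)-4-benzyl-3-{2-[4-(triisopropylsilyloxy)phenyl]acetyl}-1,3-oxazolidin-2-one | O=C(Cc1ccc(O[Si](C(C)C)(C(C)C)C(C)C)cc1)N1[C@@H](Cc2ccccc2)COC1=O | intermediate
9 | 3-bromophenol | Oc1cccc(Br)c1 | starting material
10 | prenyl bromide (1-bromo-3-methylbut-2-ene) | CC(C)=CCBr | starting material
11 | sodium 3-bromophenoxide | [Na+].[O-]c1cccc(Br)c1 | intermediate
12 | 5-bromo-2-(3-methylbut-2-en-1-yl)phenol | CC(C)=CCc1ccc(Br)cc1O | intermediate
13 | [5-bromo-2-(3-methylbut-2-en-1-yl)phenoxy]triisopropylsilane | CC(C)=CCc1ccc(Br)cc1O[Si](C(C)C)(C(C)C)C(C)C | intermediate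
14 | methyl (2S)-oxirane-2-carboxylate | COC(=O)[C@@H]1CO1 | starting material
15 | [4-(3-methylbut-2-en-1-yl)-3-(triisopropylsilyloxy)phenyl]magnesium bromide | CC(C)=CCc1ccc([Mg]Br)cc1O[Si](C(C)C)(C(C)C)C(C)C | intermediate
16 | bromomagnesium alkoxide of 17 | COC(=O)[C@@H](O[Mg]Br)Cc1ccc(CC=C(C)C)c(O[Si](C(C)C)(C(C)C)C(C)C)c1 | intermediate
17 | methyl (2S)-2-hydroxy-3-[4-(3-methylbut-2-en-1-yl)-3-(triisopropylsilyloxy)phenyl]propanoate | COC(=O)[C@@H](O)Cc1ccc(CC=C(C)C)c(O[Si](C(C)C)(C(C)C)C(C)C)c1 | intermediate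
18 | methyl (2S)-3-[4-(3-methylbut-2-en-1-yl)-3-(triisopropylsilyloxy)phenyl]-2-(trifluoromethylsulfonyloxy)propanoate | COC(=O)[C@@H](OS(=O)(=O)C(F)(F)F)Cc1ccc(CC=C(C)C)c(O[Si](C(C)C)(C(C)C)C(C)C)c1 | intermediate
19 | sodium (Z)-enolate of 8 | [Na+].[O-]/C(=C\c1ccc(O[Si](C(C)C)(C(C)C)C(C)C)cc1)N1[C@@H](Cc2ccccc2)COC1=O | intermediate
20 | methyl (2S,3S)-4-[(4S)-4-benzyl-2-oxo-1,3-oxazolidin-3-yl]-2-[4-(3-methylbut-2-en-1-yl)-3-(triisopropylsilyloxy)benzyl]-4-oxo-3-[4-(triisopropylsilyloxy)phenyl]butanoate | COC(=O)[C@@H](Cc1ccc(CC=C(C)C)c(O[Si](C(C)C)(C(C)C)C(C)C)c1)[C@H](C(=O)N1[C@@H](Cc2ccccc2)COC1=O)c1ccc(O[Si](C(C)C)(C(C)C)C(C)C)cc1 | intermediate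
21 | lithium peroxycarboxylate of 23 | COC(=O)[C@@H](Cc1ccc(CC=C(C)C)c(O[Si](C(C)C)(C(C)C)C(C)C)c1)[C@H](C(=O)O[O-])c1ccc(O[Si](C(C)C)(C(C)C)C(C)C)cc1.[Li+] | intermediate
22 | lithium carboxylate of 23 | COC(=O)[C@@H](Cc1ccc(CC=C(C)C)c(O[Si](C(C)C)(C(C)C)C(C)C)c1)[C@H](C(=O)[O-])c1ccc(O[Si](C(C)C)(C(C)C)C(C)C)cc1.[Li+] | intermediate
23 | (2S,3S)-4-methoxy-3-[4-(3-methylbut-2-en-1-yl)-3-(triisopropylsilyloxy)benzyl]-4-oxo-2-[4-(triisopropylsilyloxy)phenyl]butanoic acid | COC(=O)[C@@H](Cc1ccc(CC=C(C)C)c(O[Si](C(C)C)(C(C)C)C(C)C)c1)[C@H](C(=O)O)c1ccc(O[Si](C(C)C)(C(C)C)C(C)C)cc1 | intermediate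
24 | (2S,3S)-3-[3-hydroxy-4-(3-methylbut-2-en-1-yl)benzyl]-2-(4-hydroxyphenyl)-4-methoxy-4-oxobutanoic acid | COC(=O)[C@@H](Cc1ccc(CC=C(C)C)c(O)c1)[C@H](C(=O)O)c1ccc(O)cc1 | target

**Total step count:** 11
**Longest linear sequence:** 7 steps (1, 2, 3, 4, 9, 10, 11 or 5, 6, 7, 8, 9, 10, 11)

**Three steps most likely to fail**

**Step 9 (key coupling).**
- Risk: the enolate may act as a base and eliminate triflic acid from 18 to give the cinnamate. The triflate may racemise through triflate exchange. The chiral enolate and the chiral electrophile may also be a mismatched pair.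
- Fallback: it sets out from 13 and 8 and comes back at 20. It replaces the ionic displacement by an oxidative enolate heterocoupling.
- Negishi coupling of 13 with BrZnCH2CH2CO2Me (Pd(OAc)2, SPhos, THF, 50 °C) gives methyl 3-[4-(3-methylbut-2-en-1-yl)-3-(triisopropylsilyloxy)phenyl]propanoate F1.
- Compounds 8 and F1 are deprotonated together with LiN(iPr)2 (2.2 equiv, THF, −78 °C). This gives the lithium (Z)-enolate of the imide F2 and the lithium enolate of the ester F3.
- Copper bis(2-ethylhexanoate) (2.2 equiv, divalent copper as one-electron oxidant, −78 °C → rt) then joins the two α-carbons.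
- The auxiliary again fixes the aryl-bearing centre, but the ester-bearing centre is only partly controlled. Compound 20 therefore has to be separated by chromatography from the (2R,3S)-epimer of the coupled imide F4.

**Step 5 (C-prenylation).**
- Risk: O-prenylation, attack at C2 or C4 and double alkylation can push the yield of 12 down.
- Fallback: it sets out from 9 and comes back at 13. It builds the prenyl chain from a regiodefined formyl group.
- Casnati–Skattebøl ortho-formylation of 9 (MgCl2, Et3N, paraformaldehyde, MeCN, reflux) reacts at the unhindered ortho position and gives 4-bromo-2-hydroxybenzaldehyde F5.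
- Silylation (iPr3SiCl, imidazole, DMF) gives 4-bromo-2-(triisopropylsilyloxy)benzaldehyde F6.
- Reduction with iBu2AlH (CH2Cl2, −78 °C, chosen to avoid silyl migration) gives [4-bromo-2-(triisopropylsilyloxy)phenyl]methanol F7.
- An Appel reaction (CBr4, PPh3, CH2Cl2, 0 °C) gives [5-bromo-2-(bromomethyl)phenoxy]triisopropylsilane F8.
- Li2CuCl4-catalysed coupling of the benzylic bromide with Me2C=CHMgBr (THF, −20 °C) delivers 13 with the aryl bromide untouched.

**Step 10 (auxiliary removal).**
- Risk: the imide is flanked by an aryl group and a branched carbon, so attack may be slow. Endocyclic ring opening, partial saponification of the methyl ester or loss of silyl groups may then compete.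
- Fallback: it sets out from 20 and comes back at 23. It uses a soft sulfur nucleophile followed by thiophilic-metal hydrolysis instead of peroxide.
- EtSLi (EtSH, nBuLi, THF, 0 °C) transacylates the imide to S-ethyl (2S,3S)-4-methoxy-3-[4-(3-methylbut-2-en-1-yl)-3-(triisopropylsilyloxy)benzyl]-4-oxo-2-[4-(triisopropylsilyloxy)phenyl]butanethioate F9.
- AgNO3 with 2,6-lutidine in THF/H2O at rt then hydrolyses the thioester under nearly neutral conditions to 23.

**Further compounds**
F1 | step 9 | methyl 3-[4-(3-methylbut-2-en-1-yl)-3-(triisopropylsilyloxy)phenyl]propanoate | COC(=O)CCc1ccc(CC=C(C)C)c(O[Si](C(C)C)(C(C)C)C(C)C)c1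
F2 | step 9 | lithium (Z)-enolate of the imide 8 | [Li+].[O-]/C(=C\c1ccc(O[Si](C(C)C)(C(C)C)C(C)C)cc1)N1[C@@H](Cc2ccccc2)COC1=O
F3 | step 9 | lithium enolate of the ester F1 | [Li+].[O-]/C(OC)=C/Cc1ccc(CC=C(C)C)c(O[Si](C(C)C)(C(C)C)C(C)C)c1
F4 | step 9 | (2R,3S)-epimer of the coupled imide 20 | COC(=O)[C@H](Cc1ccc(CC=C(C)C)c(O[Si](C(C)C)(C(C)C)C(C)C)c1)[C@H](C(=O)N1[C@@H](Cc2ccccc2)COC1=O)c1ccc(O[Si](C(C)C)(C(C)C)C(C)C)cc1
F5 | step 5 | 4-bromo-2-hydroxybenzaldehyde | O=Cc1ccc(Br)cc1O
F6 | step 5 | 4-bromo-2-(triisopropylsilyloxy)benzaldehyde | O=Cc1ccc(Br)cc1O[Si](C(C)C)(C(C)C)C(C)C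
F7 | step 5 | [4-bromo-2-(triisopropylsilyloxy)phenyl]methanol | OCc1ccc(Br)cc1O[Si](C(C)C)(C(C)C)C(C)C
F8 | step 5 | [5-bromo-2-(bromomethyl)phenoxy]triisopropylsilane | BrCc1ccc(Br)cc1O[Si](C(C)C)(C(C)C)C(C)C
F9 | step 10 | S-ethyl (2S,3S)-4-methoxy-3-[4-(3-methylbut-2-en-1-yl)-3-(triisopropylsilyloxy)benzyl]-4-oxo-2-[4-(triisopropylsilyloxy)phenyl]butanethioate | COC(=O)[C@@H](Cc1ccc(CC=C(C)C)c(O[Si](C(C)C)(C(C)C)C(C)C)c1)[C@H](C(=O)SCC)c1ccc(O[Si](C(C)C)(C(C)C)C(C)C)cc1
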